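## Structural features

The target 24 is a 3-hydroxyisoflavanone: a chroman-4-one in which benzene ring A is fused to the oxygen heterocycle ring C (O1, C2, C3, C4, C4a, C8a), with aryl ring B and a hydroxyl group both on C3. Ring A has hydroxyls at C5 and C7 and a prenyl chain between them at C6. Ring B is joined through C1' and has a methoxy group at C2', a second prenyl chain at C3' and a hydroxyl at C4'. C3 is the only stereocentre: it is fully substituted (OH, C4, C2, C1') and (R), so it has no stereogenic neighbour to relay or correct it and no hydrogen through which it could be equilibrated. The fragile groups are the two prenyl chains (each ortho to a phenol, so open to acid-induced chroman formation and to electrophiles), the tertiary benzylic α-ketol (open to 1,2-shifts), and the O1–C2 ether β to the carbonyl. The real difficulty is the enantioselective construction of the oxygenated quaternary carbon C3 between C2 and C4 under conditions that spare these groups. The feature used is that C2 is a lone methylene bonded only to O1 and C3, beside the C3(OH)–C4(=O) ketol. The O1–C2 unit can therefore start as a methyl ether of ring A ortho to a 1,2-dicarbonyl side chain, be bonded first to the future C4 by a photochemical hydrogen transfer, and then be moved to C3 by a ketol shift that turns the five-membered ring into ring C.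

## Logic of the disconnections

24 ⇒ 23. The three phenolic O–H bonds of 24 are replaced by O–Si bonds. Silicon is chosen because it leaves with buffered fluoride, so no acid meets the prenyl chains and no strong base meets the ketol. The skeleton is unchanged; the gain is that every earlier intermediate is free of acidic phenols. The forward step must cleave three aryl silyl ethers without a 1,2-shift at C3.

23 ⇒ 22. The C2–C3 bond is cut and C2 is rejoined to C4, so the C4 ketone becomes a carbinol and the C3 carbinol becomes a ketone (the ketol shift read backwards). This takes ring B and C3 out of the ring: in 22 they are an aroyl group on a five-membered ring, and that bond can be made from two halves. The forward step must be stereospecific and downhill. The geometry was checked for both possible migrations in the syn chelate: the (S)-carbinol of 22 gives (R)-C3 in 23 either by direct C2 migration or by ring A migration followed by ring B migration.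

22 ⇒ 13 + 19. The bond between the ketone carbon and C1' of ring B is cut. This is the point of convergence; the two halves are of similar size and each already holds its prenyl chain and ether pattern. The forward step needs a single addition of a hindered aryllithium (21) to a hindered amide with a free tertiary hydroxyl (handled as 20), without transfer of silicon from the neighbouring phenolic oxygen to that alkoxide.

13 ⇒ 12. The amide C–N bond is exchanged for the C–O bond of a methyl ester. The ester is the carbonyl partner best tolerated by the photochemical step; the amide guarantees a ketone on addition. The demand is an aminolysis that leaves the tertiary carbinol and the aryl silyl ethers alone.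

12 ⇒ 10 (through 11). The bond between the ring methylene and the carbinol carbon is cut. This opens the five-membered ring, removes the only stereocentre and returns the methylene to a methyl ether. 10 is a flat, achiral arene that already contains every carbon and oxygen of ring A, C2, C4 and C3. The forward step must take hydrogen only from the OCH3 group and must bond to one face of the ketyl carbon.

10 ⇒ 9 ⇒ 8. The two O–Si bonds are cut, then O–CH2 acetal bonds are put in their place. The exchange is needed because acetal ethers direct the metalations but have activated OCH2O hydrogens next to the ketone, while silyl ethers are photochemically innocent but cannot direct. The demand is an acetal cleavage mild enough for the prenyl chain and the ortho-hydroxyaryl keto ester.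

8 ⇒ 5 + 6. The aryl–carbonyl bond is cut beside the methoxy group. The acylation is placed before the change to silyl ethers: an electrophilic acylation of the silyl ethers would bring protic and Lewis acid to the prenyl chain, whereas metalation of 5 is directed by its ether groups. The two open ring positions of 5 are equivalent, so no regiochemical question arises. The demand is mono-acylation by 6.

5 ⇒ 2 + 3, and 2 ⇒ 1. The aryl–CH2 bond of the prenyl chain is cut, then the two acetal O–C bonds. This reaches a commercial phenol in which the future O1 is already marked as the methyl ether. The demand is lithiation between the two acetal oxygens in preference to the positions beside the methoxy group.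

19 ⇒ 18 ⇒ 17 ⇒ 15 + 3, and 15 ⇒ 14. The O–Si bond, the acetal for the phenol, the aryl–CH2 bond of the prenyl chain (between methoxy and acetal oxygen) and the acetal O–C bond are cut in turn. The bromine that becomes C1'–Li and the C2' methoxy group come from the commercial phenol 14. The demand is deprotonation by an amide base that does not exchange the bromine.

## Other disconnections considered

Alternative 1: The cut is at the C3–O bond of the tertiary alcohol, with a C2–O bond made and later removed. The isoflavone A1 (tris(methoxymethyl) ether, C2=C3) would be epoxidised with tert-butyl hydroperoxide and KOH under a chiral cinchona-derived ammonium salt (Weitz–Scheffer type) to the oxirane A2. The C2–O bond of A2 would then be cleaved reductively.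
- In favour: nucleophilic epoxidation of isoflavones, including its phase-transfer asymmetric form, is an established reaction type. All skeletal carbons are in place before the stereocentre is made. On certainty of the stereo-defining step this plan is the better one.
- Against: the enone of A1 is a vinylogous carbonate deactivated by the C5 and C7 oxygens and shielded by the ortho-substituted ring B. The opening of A2 is the weak point: hydride must go to the acetal carbon C2 only, beside a ketone and two prenyl alkenes, which excludes hydrogenolysis, and Lewis acids that ionise C2–O invite a semipinacol shift. Removal of three methoxymethyl ethers at the end needs acid near both prenyl chains.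
- Comparison: in structure A1 is as flat and simple as 10. In mechanism the epoxidation is better founded than step 6, but the ring opening is no better founded than step 13. In step count it is expected to be equal or slightly longer (an isoflavone in about nine steps, then three more).

Alternative 2: The cuts are at C3–O and C2–C3, with O1–C2 left for a later etherification. Rh2(OAc)4 would turn the diazo ketone A3 into a carbene that takes up water; the oxonium ylide would be steered by a chiral phosphoric acid onto formaldehyde to give the diol ketone A4. Desilylation of the ring A oxygen, Mitsunobu closure at the primary alcohol and deprotection would follow.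
- In favour: C3 is made with its hydroxyl and with C2 in one operation from three components, and ring C is then closed by a simple primary etherification. In convergence it is the better plan.
- Against: the rhodium carbene sits beside two electron-rich prenyl alkenes (cyclopropanation) and OCH2O and OCH3 groups (C–H insertion). The diazo carbon is flanked by the ortho-methoxy ring B and a 2,6-dioxygenated aroyl group. Plain O–H insertion by proton shift of the ylide bypasses the trapping. Formaldehyde offers the catalyst little to distinguish faces. A4 is itself a ketol that can shift, and acid is again needed at the end.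
- Comparison: on step count it is about equal. On mechanism it is equal, in that both stereo-defining steps go beyond what is established for such substrates. Its chemoselectivity toward the prenyl groups is judged worse than that of an excited ketone held at high dilution.

Alternative 3: The cut is at C3–C4. A chiral triazolylidene would convert the ring A aldehyde of the keto-aldehyde A5 into an acyl-anion equivalent that adds to the ring B aryl ketone, closing ring C and giving the protected isoflavanone A6, one deprotection from the target.
- In favour: intramolecular crossed benzoin addition of an aldehyde to a ketone is an established way to 3-hydroxychroman-4-ones with a fully substituted carbinol. The key step forms ring C and C3 directly in their final form. On precedent for the stereo-defining step, and on the number of steps after it, this plan is the better one.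
- Against: the aldehyde of A5 is flanked by two ortho oxygens and is very electron-rich, which slows formation of the acyl-anion equivalent. The acceptor is an electron-rich ortho-methoxy aryl ketone. The base needed for the carbene can trigger intramolecular aldol condensation of the aryloxymethyl ketone onto the aldehyde. Ring A needs one free phenol (the future O1) set apart from two protected ones, which costs selective protection steps that the chosen plan gets for nothing from 1. Acidic removal of three methoxymethyl ethers closes the route.
- Comparison: in structure both plans end in the same ring system; A5 is more elaborate than 10 but needs no rearrangement. In mechanism Alternative 3 stands on firmer ground. In step count the two are expected to be about equal (roughly twelve to fourteen). The chosen plan is kept for its simple ring A differentiation, its acid-free end-game and the single flat precursor 10.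

Key step: step 6

Remarks on the chemistry:
- The route is written for the ligand enantiomer that gives the (3S)-carbinol 12. The sense of induction cannot be predicted with confidence for this step, and that enantiomer would be identified by a test reaction.
- Abbreviations: prenyl = 3-methylbut-2-en-1-yl; TBS = tert-butyldimethylsilyl; MOM = methoxymethyl; OTf = trifluoromethanesulfonate.

Step 1
Reactants: 1 5-methoxyresorcinol (5-methoxybenzene-1,3-diol)
Product: 2 1-methoxy-3,5-bis(methoxymethoxy)benzene
Conditions: NaH, MOMCl, DMF, 0 °C → rt
Reagents that add atoms: chloromethyl methyl ether (MOMCl), COCCl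
Why: Williamson-type O-alkylation of the two sodium phenoxides by the reactive α-chloro ether; the acetal ethers are the directing groups for the two metalations that follow.

Step 2
Reactants: 2 1-methoxy-3,5-bis(methoxymethoxy)benzene; 3 prenyl bromide (1-bromo-3-methylbut-2-ene)
Product: 5 5-methoxy-1,3-bis(methoxymethoxy)-2-prenylbenzene, via aryllithium 4 (not isolated)
Conditions: n-BuLi, THF, 0 °C; then 3, −78 °C → rt
Reagents that add atoms: prenyl bromide 3, CC(C)=CCBr
Why: Directed ortho-metalation goes to the ring position between the two OCH2OCH3 groups, which bind lithium better than OCH3, and the aryllithium displaces bromide at the primary allylic carbon (SN2). Any isomer metalated beside the methoxy group would be removed at this stage.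

Step 3
Reactants: 5 5-methoxy-1,3-bis(methoxymethoxy)-2-prenylbenzene; 6 dimethyl oxalate
Product: 8 methyl 2-[6-methoxy-2,4-bis(methoxymethoxy)-3-prenylphenyl]-2-oxoacetate, via aryllithium 7 (not isolated)
Conditions: n-BuLi, TMEDA, THF, −20 → 0 °C; cannulated into 6 (3 equiv), THF, −78 °C; aq. NH4Cl
Reagents that add atoms: dimethyl oxalate 6, COC(=O)C(=O)OC
Why: Second directed ortho-metalation at one of the two equivalent ring hydrogens, each flanked by OCH3 and OCH2OCH3, then acylation of the aryllithium by excess dialkyl oxalate. The reaction should stop at the α-keto ester because the tetrahedral adduct persists at −78 °C and the ketone formed is shielded by two ortho substituents.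

Step 4
Reactants: 8 methyl 2-[6-methoxy-2,4-bis(methoxymethoxy)-3-prenylphenyl]-2-oxoacetate
Product: 9 methyl 2-[2,4-dihydroxy-6-methoxy-3-prenylphenyl]-2-oxoacetate
Conditions: HCl (0.5 M), MeOH, 35 °C
Reagents that add atoms: none
Why: Acid-catalysed acetal exchange with methanol frees both phenols and releases dimethoxymethane. Dilute acid at low temperature is chosen to leave the prenyl chain uncyclised, and methanol as solvent keeps the side chain as the methyl ester.

Step 5
Reactants: 9 methyl 2-[2,4-dihydroxy-6-methoxy-3-prenylphenyl]-2-oxoacetate
Product: 10 methyl 2-[2,4-bis(tert-butyldimethylsilyloxy)-6-methoxy-3-prenylphenyl]-2-oxoacetate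
Conditions: TBSOTf, 2,6-lutidine, CH2Cl2, −20 → 0 °C
Reagents that add atoms: tert-butyldimethylsilyl trifluoromethanesulfonate (TBSOTf), CC(C)(C)[Si](C)(C)OS(=O)(=O)C(F)(F)F
Why: Silylation of phenols by a silyl triflate with a hindered pyridine base, fast enough for the hindered, hydrogen-bonded phenol beside the ketone. The silyl ethers remove the phenolic proton that would quench the excited ketone, offer no activated C–H bond next to it, and leave later with fluoride.

Step 6
Reactants: 10 methyl 2-[2,4-bis(tert-butyldimethylsilyloxy)-6-methoxy-3-prenylphenyl]-2-oxoacetate
Product: 12 methyl (3S)-4,6-bis(tert-butyldimethylsilyloxy)-3-hydroxy-5-prenyl-2,3-dihydro-1-benzofuran-3-carboxylate, via 1,5-biradical 11 (not isolated)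
Conditions: Sc(OTf)3 (20 mol%), chiral 2,6-bis(4-isopropyl-2-oxazolin-2-yl)pyridine (24 mol%, whichever enantiomer leads to the (3S)-carbinol), 4 Å MS, CH2Cl2 (2 mM, degassed), hν (405 nm LED, flow), −40 °C
Reagents that add atoms: none
Why: Proposed new method: Sc(OTf)3 carrying the chiral ligand chelates the ketone and ester carbonyl oxygens of 10, which should shift the absorption of bound substrate to longer wavelength so that 405 nm light excites mainly the complex; after intersystem crossing the ketone oxygen, through the lone pair not held by scandium, abstracts hydrogen from the ortho OCH3 group in a seven-membered transition state to give the triplet 1,5-biradical 11, which after spin inversion combines at carbon. The closest known reaction type is the racemic Norrish–Yang photocyclisation of ortho-alkoxyphenyl ketones and ortho-alkoxyphenylglyoxylates to 3-hydroxy-2,3-dihydrobenzofurans; the closest known control element is chiral Lewis acid catalysis of excited-state reactions of chelating carbonyl compounds, which covers cycloadditions and not hydrogen abstraction. The five-membered ring is closed by radical–radical combination of the 1,5-biradical (Yang cyclisation), its size being fixed by the 1,6-hydrogen transfer. The new stereocentre is set when the bond forms: the two ortho substituents twist the aryl ring out of the chelate plane, so OCH3 lies on one face of the ketyl and the large silyloxy group on the other, the isopropyl groups of the ligand should admit only one of these two twisted forms, and the short-lived biradical should close faster than the aryl–carbon bond rotates. Site selectivity of the hydrogen transfer is needed and the substrate secures it: the other ortho group is a silyl ether without activated C–H bonds, the ester OCH3 is held away from the ketone oxygen in the chelate (which should also suppress Norrish type-two cleavage on the ester side), and the prenyl hydrogens on the meta carbon are out of reach. Chemoselectivity against bimolecular quenching or Paternò–Büchi addition by the prenyl alkene is sought by working at 2 mM in flow, and a racemic background reaction is limited by the weak absorption of free 10 at 405 nm.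

Step 7
Reactants: 12 methyl (3S)-4,6-bis(tert-butyldimethylsilyloxy)-3-hydroxy-5-prenyl-2,3-dihydro-1-benzofuran-3-carboxylate
Product: 13 (3S)-4,6-bis(tert-butyldimethylsilyloxy)-3-hydroxy-N-methoxy-N-methyl-5-prenyl-2,3-dihydro-1-benzofuran-3-carboxamide
Conditions: Me(MeO)NH·HCl, AlMe3, CH2Cl2, 0 → 35 °C; aq. potassium sodium tartrate
Reagents that add atoms: N,O-dimethylhydroxylamine hydrochloride, CNOC.Cl
Why: Aminolysis of the ester by the aluminium amide formed in the flask (Weinreb amide synthesis). The tertiary hydroxyl is held as an aluminium alkoxide, a poor nucleophile toward the neighbouring silyl ether, and the stereocentre has no hydrogen and no leaving group, so it is untouched.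

Step 8
Reactants: 14 4-bromo-3-methoxyphenol
Product: 15 1-bromo-2-methoxy-4-(methoxymethoxy)benzene
Conditions: NaH, MOMCl, DMF, 0 °C → rt
Reagents that add atoms: chloromethyl methyl ether (MOMCl), COCCl
Why: Williamson-type O-alkylation of the phenoxide; the acetal ether is the directing group for step 9.

Step 9
Reactants: 15 1-bromo-2-methoxy-4-(methoxymethoxy)benzene; 3 prenyl bromide
Product: 17 1-bromo-2-methoxy-4-(methoxymethoxy)-3-prenylbenzene, via aryllithium 16 (not isolated)
Conditions: lithium 2,2,6,6-tetramethylpiperidide (from the amine and n-BuLi, 0 °C), THF, −78 °C; then 3, −78 → −20 °C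
Reagents that add atoms: prenyl bromide 3, CC(C)=CCBr
Why: Directed ortho-metalation with a lithium amide, which removes the proton flanked by OCH3 and OCH2OCH3 (the most acidic and best coordinated site) and, unlike an alkyllithium, does not exchange the bromine. The aryllithium is then alkylated at the primary allylic carbon of 3 (SN2).

Step 10
Reactants: 17 1-bromo-2-methoxy-4-(methoxymethoxy)-3-prenylbenzene
Product: 18 4-bromo-3-methoxy-2-prenylphenol
Conditions: HCl (0.5 M), MeOH, 35 °C
Reagents that add atoms: none
Why: Acid-catalysed acetal exchange with methanol, mild enough for a single ortho-prenyl phenol; the aryl bromide and the methyl ether are inert.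

Step 11
Reactants: 18 4-bromo-3-methoxy-2-prenylphenol
Product: 19 [4-bromo-3-methoxy-2-prenylphenoxy](tert-butyl)dimethylsilane
Conditions: TBSCl, imidazole, DMF, rt
Reagents that add atoms: tert-butyldimethylsilyl chloride (TBSCl), CC(C)(C)[Si](C)(C)Cl
Why: Standard imidazole-mediated silylation of a phenol. The silyl ether is para to the bromine, so the later aryllithium cannot undergo silyl migration, and it leaves with fluoride at the end together with the ring A groups.

Step 12
Reactants: 13 (3S)-4,6-bis(tert-butyldimethylsilyloxy)-3-hydroxy-N-methoxy-N-methyl-5-prenyl-2,3-dihydro-1-benzofuran-3-carboxamide; 19 [4-bromo-3-methoxy-2-prenylphenoxy](tert-butyl)dimethylsilane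
Product: 22 [(3S)-4,6-bis(tert-butyldimethylsilyloxy)-3-hydroxy-5-prenyl-2,3-dihydro-1-benzofuran-3-yl][4-(tert-butyldimethylsilyloxy)-2-methoxy-3-prenylphenyl]methanone, via lithium alkoxide 20 (not isolated), via aryllithium 21 (not isolated)
Conditions: 13, LiN(SiMe3)2, THF, −78 °C; 19, n-BuLi, THF, −78 °C; combined (1.5 equiv of 21), −78 → −40 °C; aq. NH4Cl at −78 °C
Reagents that add atoms: none
Why: Weinreb ketone synthesis: bromine–lithium exchange gives 21, which should add once to the N-methoxy-N-methylamide because the chelated tetrahedral adduct does not collapse before the cold quench. The hydroxyl is deprotonated beforehand with the inexpensive amide base so that no 21 is consumed as a base, and the stereocentre carries no acidic hydrogen.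

Step 13
Reactants: 22 [(3S)-4,6-bis(tert-butyldimethylsilyloxy)-3-hydroxy-5-prenyl-2,3-dihydro-1-benzofuran-3-yl][4-(tert-butyldimethylsilyloxy)-2-methoxy-3-prenylphenyl]methanone
Product: 23 (3R)-5,7-bis(tert-butyldimethylsilyloxy)-3-[4-(tert-butyldimethylsilyloxy)-2-methoxy-3-prenylphenyl]-3-hydroxy-6-prenyl-2,3-dihydro-4H-chromen-4-one
Conditions: Zn(OTf)2 (1.0 equiv), 2,6-di-tert-butyl-4-methylpyridine (0.3 equiv), 4 Å MS, ClCH2CH2Cl, 60 °C
Reagents that add atoms: none
Why: α-Ketol (acyloin) rearrangement with ring expansion, the reaction type by which 1-acylcycloalkanols give 2-hydroxycycloalkanones: Zn(OTf)2 holds the carbonyl and hydroxyl oxygens syn, the ring methylene migrates from the carbinol carbon to the ketone carbon on the face it already occupies, and the (S)-carbinol of 22 is thereby transferred stereospecifically to (R)-C3. Relief of the crowded five-membered ring and conjugation of the new C4 carbonyl with ring A should drive the shift; migration of the ring A carbon instead would lead, after a second shift of ring B, to 23 with the same configuration. The hindered pyridine traps adventitious acid that could ionise the carbinol or attack the prenyl chains.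

Step 14
Reactants: 23 (3R)-5,7-bis(tert-butyldimethylsilyloxy)-3-[4-(tert-butyldimethylsilyloxy)-2-methoxy-3-prenylphenyl]-3-hydroxy-6-prenyl-2,3-dihydro-4H-chromen-4-one
Product: 24 (3R)-3,5,7-trihydroxy-3-[4-hydroxy-2-methoxy-3-prenylphenyl]-6-prenyl-2,3-dihydro-4H-chromen-4-one (target)
Conditions: TBAF, AcOH, THF, 0 °C
Reagents that add atoms: none
Why: Fluoride-induced cleavage of the three aryl silyl ethers. Acetic acid buffers the phenoxides so the ketol is not exposed to base, no acid strong enough to cyclise the prenyl chains is present, and C3 has no hydrogen and is not affected.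

## Compound list

1 | 5-methoxyresorcinol (5-methoxybenzene-1,3-diol) | COc1cc(O)cc(O)c1 | starting material
2 | 1-methoxy-3,5-bis(methoxymethoxy)benzene | COCOc1cc(OC)cc(OCOC)c1 | intermediate
3 | prenyl bromide (1-bromo-3-methylbut-2-ene) | CC(C)=CCBr | starting material
4 | [4-methoxy-2,6-bis(methoxymethoxy)phenyl]lithium | [Li]c1c(OCOC)cc(OC)cc1OCOC | intermediate
5 | 5-methoxy-1,3-bis(methoxymethoxy)-2-(3-methylbut-2-en-1-yl)benzene | COCOc1cc(OC)cc(OCOC)c1CC=C(C)C | intermediate
6 | dimethyl oxalate | COC(=O)C(=O)OC | starting material
7 | [6-methoxy-2,4-bis(methoxymethoxy)-3-(3-methylbut-2-en-1-yl)phenyl]lithium | [Li]c1c(OC)cc(OCOC)c(CC=C(C)C)c1OCOC | intermediate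
8 | methyl 2-[6-methoxy-2,4-bis(methoxymethoxy)-3-(3-methylbut-2-en-1-yl)phenyl]-2-oxoacetate | COC(=O)C(=O)c1c(OC)cc(OCOC)c(CC=C(C)C)c1OCOC | intermediate
9 | methyl 2-[2,4-dihydroxy-6-methoxy-3-(3-methylbut-2-en-1-yl)phenyl]-2-oxoacetate | COC(=O)C(=O)c1c(OC)cc(O)c(CC=C(C)C)c1O | intermediate
10 | methyl 2-[2,4-bis(tert-butyldimethylsilyloxy)-6-methoxy-3-(3-methylbut-2-en-1-yl)phenyl]-2-oxoacetate | COC(=O)C(=O)c1c(OC)cc(O[Si](C)(C)C(C)(C)C)c(CC=C(C)C)c1O[Si](C)(C)C(C)(C)C | intermediate
11 | triplet 1,5-biradical from 10 (ketyl carbon and aryloxymethyl carbon; drawn without the bound scandium) | COC(=O)[C](O)c1c(O[CH2])cc(O[Si](C)(C)C(C)(C)C)c(CC=C(C)C)c1O[Si](C)(C)C(C)(C)C | intermediate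
12 | methyl (3S)-4,6-bis(tert-butyldimethylsilyloxy)-3-hydroxy-5-(3-methylbut-2-en-1-yl)-2,3-dihydro-1-benzofuran-3-carboxylate | COC(=O)[C@@]1(O)COc2cc(O[Si](C)(C)C(C)(C)C)c(CC=C(C)C)c(O[Si](C)(C)C(C)(C)C)c21 | intermediate
13 | (3S)-4,6-bis(tert-butyldimethylsilyloxy)-3-hydroxy-N-methoxy-N-methyl-5-(3-methylbut-2-en-1-yl)-2,3-dihydro-1-benzofuran-3-carboxamide | CON(C)C(=O)[C@@]1(O)COc2cc(O[Si](C)(C)C(C)(C)C)c(CC=C(C)C)c(O[Si](C)(C)C(C)(C)C)c21 | intermediate
14 | 4-bromo-3-methoxyphenol | COc1cc(O)ccc1Br | starting material
15 | 1-bromo-2-methoxy-4-(methoxymethoxy)benzene | COCOc1ccc(Br)c(OC)c1 | intermediate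
16 | [3-bromo-2-methoxy-6-(methoxymethoxy)phenyl]lithium | [Li]c1c(OCOC)ccc(Br)c1OC | intermediate
17 | 1-bromo-2-methoxy-4-(methoxymethoxy)-3-(3-methylbut-2-en-1-yl)benzene | COCOc1ccc(Br)c(OC)c1CC=C(C)C | intermediate
18 | 4-bromo-3-methoxy-2-(3-methylbut-2-en-1-yl)phenol | COc1c(Br)ccc(O)c1CC=C(C)C | intermediate
19 | [4-bromo-3-methoxy-2-(3-methylbut-2-en-1-yl)phenoxy](tert-butyl)dimethylsilane | COc1c(Br)ccc(O[Si](C)(C)C(C)(C)C)c1CC=C(C)C | intermediate
20 | lithium alkoxide of 13 (lithium (3S)-3-olate) | CON(C)C(=O)[C@@]1(O[Li])COc2cc(O[Si](C)(C)C(C)(C)C)c(CC=C(C)C)c(O[Si](C)(C)C(C)(C)C)c21 | intermediate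
21 | [4-(tert-butyldimethylsilyloxy)-2-methoxy-3-(3-methylbut-2-en-1-yl)phenyl]lithium | [Li]c1ccc(O[Si](C)(C)C(C)(C)C)c(CC=C(C)C)c1OC | intermediate
22 | [(3S)-4,6-bis(tert-butyldimethylsilyloxy)-3-hydroxy-5-(3-methylbut-2-en-1-yl)-2,3-dihydro-1-benzofuran-3-yl][4-(tert-butyldimethylsilyloxy)-2-methoxy-3-(3-methylbut-2-en-1-yl)phenyl]methanone | COc1c(C(=O)[C@@]2(O)COc3cc(O[Si](C)(C)C(C)(C)C)c(CC=C(C)C)c(O[Si](C)(C)C(C)(C)C)c32)ccc(O[Si](C)(C)C(C)(C)C)c1CC=C(C)C | intermediate
23 | (3R)-5,7-bis(tert-butyldimethylsilyloxy)-3-[4-(tert-butyldimethylsilyloxy)-2-methoxy-3-(3-methylbut-2-en-1-yl)phenyl]-3-hydroxy-6-(3-methylbut-2-en-1-yl)-2,3-dihydro-4H-chromen-4-one | COc1c([C@@]2(O)COc3cc(O[Si](C)(C)C(C)(C)C)c(CC=C(C)C)c(O[Si](C)(C)C(C)(C)C)c3C2=O)ccc(O[Si](C)(C)C(C)(C)C)c1CC=C(C)C | intermediate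
24 | (3R)-3,5,7-trihydroxy-3-[4-hydroxy-2-methoxy-3-(3-methylbut-2-en-1-yl)phenyl]-6-(3-methylbut-2-en-1-yl)-2,3-dihydro-4H-chromen-4-one | COc1c([C@@]2(O)COc3cc(O)c(CC=C(C)C)c(O)c3C2=O)ccc(O)c1CC=C(C)C | target

## Step count and least certain steps

Total: 14 steps. Longest linear sequence: 10 steps (steps 1–7, then 12, 13 and 14, from 1). The ring B branch has 4 steps (8–11) before the union in step 12.

Step 6 (key step, proposed new method). Several processes may fail:
- Hydrogen transfer may be slow, because the scandium-bound, electron-rich aryl ketone may have a poorly reactive excited state and an OCH3 group is a weak hydrogen donor.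
- Facial discrimination may be poor, or a racemic background reaction of unbound 10 may compete.
- The prenyl double bond of a second molecule may quench the excited ketone or add to it.
- The product, an α-hydroxy ester, may hold on to scandium and stop turnover.

The fallback uses known chemistry; it sets out from 10 and comes back at 12. Irradiation of 10 without Lewis acid (365 nm, degassed acetonitrile, 2 mM), as an ordinary Norrish–Yang cyclisation, would give the racemic methyl 4,6-bis(tert-butyldimethylsilyloxy)-3-hydroxy-5-prenyl-2,3-dihydro-1-benzofuran-3-carboxylate F1. Preparative chromatography on a chiral stationary phase would separate 12 from the (3R)-enantiomer F2, which is set aside. The configuration of the enantiomer carried on would then have to be assigned, for example by anomalous-dispersion X-ray analysis of a crystalline derivative.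

Step 13. The shift may stop short of completion if the silylated chromanone is not clearly more stable than 22 (crowding between the C5 silyloxy group and the C4 carbonyl). It may rest at the isomer formed by ring A migration. A non-chelated pathway or ionisation of the electron-rich benzylic carbinol would erode the configuration. The fallback sets out from 22 and comes back at 24, reversing the order of the last two operations. Buffered fluoride (TBAF, AcOH, THF, 0 °C) would first remove all three silyl groups to give [(3S)-3,4,6-trihydroxy-5-prenyl-2,3-dihydro-1-benzofuran-3-yl](4-hydroxy-2-methoxy-3-prenylphenyl)methanone F3. The ketol shift would then be run on F3 with Zn(OTf)2 in acetonitrile at 40 °C, where the hydrogen bond from the new C5 hydroxyl to the C4 carbonyl adds driving force.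

Step 12. The silyl group on the phenolic oxygen next to the carbinol may migrate to the tertiary lithium alkoxide, which would block the later ketol shift. Addition to the doubly hindered amide may also be slow, so that warming is needed and the migration gains time. The fallback sets out from 13 and comes back at 22. The hydroxyl would be capped (TMSOTf, 2,6-lutidine, CH2Cl2, −78 °C) as the trimethylsilyl ether of the amide F4. Addition of 21 to F4 would give the silylated ketone F5 with no alkoxide present. Citric acid in methanol would then remove the tertiary trimethylsilyl ether and leave the aryl silyl ethers in place.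

Step 9. Deprotonation may be incomplete, or may occur beside the bromine with loss of LiBr, and bromine may scramble between aryllithium and unreacted bromide before alkylation is complete. The fallback sets out from 3 and a new starting material and comes back at 21; it avoids any base in the presence of an aryl bromide. In sequence:
- 4-chloro-3-methoxyphenol F6 would be converted (NaH, MOMCl) into 1-chloro-2-methoxy-4-(methoxymethoxy)benzene F7.
- F7 would be lithiated with n-BuLi between the two oxygens (the chloride does not exchange) and alkylated with 3 to give 1-chloro-2-methoxy-4-(methoxymethoxy)-3-prenylbenzene F8.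
- Acidic methanol would give 4-chloro-3-methoxy-2-prenylphenol F9.
- TBSCl and imidazole would give tert-butyl[4-chloro-3-methoxy-2-prenylphenoxy]dimethylsilane F10.
- Reductive lithiation of F10 with lithium 4,4'-di-tert-butylbiphenylide in THF at −78 °C would deliver 21.

Step 4. The prenyl chain may close onto one of the freed flanking phenols under acid, and the ortho-hydroxyaryl keto ester may lactonise with loss of methanol. The fallback sets out from 8 and comes back at 9; it replaces protic acetal exchange by silyl transfer. TMSOTf with 2,2'-bipyridyl in CH2Cl2 at 0 °C, a known way to convert aryl methoxymethyl ethers into aryl silyl ethers without free acid, would give methyl 2-[6-methoxy-3-prenyl-2,4-bis(trimethylsilyloxy)phenyl]-2-oxoacetate F11. F11 would be hydrolysed to 9 on neutral aqueous work-up.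

## Further compounds

F1 | step 6 | racemic methyl 4,6-bis(tert-butyldimethylsilyloxy)-3-hydroxy-5-(3-methylbut-2-en-1-yl)-2,3-dihydro-1-benzofuran-3-carboxylate | COC(=O)C1(O)COc2cc(O[Si](C)(C)C(C)(C)C)c(CC=C(C)C)c(O[Si](C)(C)C(C)(C)C)c21
F2 | step 6 | methyl (3R)-4,6-bis(tert-butyldimethylsilyloxy)-3-hydroxy-5-(3-methylbut-2-en-1-yl)-2,3-dihydro-1-benzofuran-3-carboxylate | COC(=O)[C@]1(O)COc2cc(O[Si](C)(C)C(C)(C)C)c(CC=C(C)C)c(O[Si](C)(C)C(C)(C)C)c21
F3 | step 13 | [(3S)-3,4,6-trihydroxy-5-(3-methylbut-2-en-1-yl)-2,3-dihydro-1-benzofuran-3-yl][4-hydroxy-2-methoxy-3-(3-methylbut-2-en-1-yl)phenyl]methanone | COc1c(C(=O)[C@@]2(O)COc3cc(O)c(CC=C(C)C)c(O)c32)ccc(O)c1CC=C(C)C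
F4 | step 12 | (3S)-4,6-bis(tert-butyldimethylsilyloxy)-N-methoxy-N-methyl-5-(3-methylbut-2-en-1-yl)-3-(trimethylsilyloxy)-2,3-dihydro-1-benzofuran-3-carboxamide | CON(C)C(=O)[C@@]1(O[Si](C)(C)C)COc2cc(O[Si](C)(C)C(C)(C)C)c(CC=C(C)C)c(O[Si](C)(C)C(C)(C)C)c21
F5 | step 12 | [(3S)-4,6-bis(tert-butyldimethylsilyloxy)-5-(3-methylbut-2-en-1-yl)-3-(trimethylsilyloxy)-2,3-dihydro-1-benzofuran-3-yl][4-(tert-butyldimethylsilyloxy)-2-methoxy-3-(3-methylbut-2-en-1-yl)phenyl]methanone | COc1c(C(=O)[C@@]2(O[Si](C)(C)C)COc3cc(O[Si](C)(C)C(C)(C)C)c(CC=C(C)C)c(O[Si](C)(C)C(C)(C)C)c32)ccc(O[Si](C)(C)C(C)(C)C)c1CC=C(C)C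
F6 | step 9 | 4-chloro-3-methoxyphenol | COc1cc(O)ccc1Cl
F7 | step 9 | 1-chloro-2-methoxy-4-(methoxymethoxy)benzene | COCOc1ccc(Cl)c(OC)c1
F8 | step 9 | 1-chloro-2-methoxy-4-(methoxymethoxy)-3-(3-methylbut-2-en-1-yl)benzene | COCOc1ccc(Cl)c(OC)c1CC=C(C)C
F9 | step 9 | 4-chloro-3-methoxy-2-(3-methylbut-2-en-1-yl)phenol | COc1c(Cl)ccc(O)c1CC=C(C)C
F10 | step 9 | tert-butyl[4-chloro-3-methoxy-2-(3-methylbut-2-en-1-yl)phenoxy]dimethylsilane | COc1c(Cl)ccc(O[Si](C)(C)C(C)(C)C)c1CC=C(C)C
F11 | step 4 | methyl 2-[6-methoxy-3-(3-methylbut-2-en-1-yl)-2,4-bis(trimethylsilyloxy)phenyl]-2-oxoacetate | COC(=O)C(=O)c1c(OC)cc(O[Si](C)(C)C)c(CC=C(C)C)c1O[Si](C)(C)C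
A1 | alternative 1 | 3-[2-methoxy-4-(methoxymethoxy)-3-(3-methylbut-2-en-1-yl)phenyl]-5,7-bis(methoxymethoxy)-6-(3-methylbut-2-en-1-yl)-4H-chromen-4-one | COc1c(-c2coc3cc(OCOC)c(CC=C(C)C)c(OCOC)c3c2=O)ccc(OCOC)c1CC=C(C)C
A2 | alternative 1 | cis-fused 2,3-epoxide of A1 (2,3-epoxyisoflavanone with the oxirane oxygen on the C3 face required for 3R) | COc1c([C@]23O[C@@H]3Oc4cc(OCOC)c(CC=C(C)C)c(OCOC)c4C2=O)ccc(OCOC)c1CC=C(C)C
A3 | alternative 2 | 1-[6-(tert-butyldimethylsilyloxy)-2,4-bis(methoxymethoxy)-3-(3-methylbut-2-en-1-yl)phenyl]-2-diazo-2-[2-methoxy-4-(methoxymethoxy)-3-(3-methylbut-2-en-1-yl)phenyl]ethan-1-one | COc1c(C(=[N+]=[N-])C(=O)c2c(O[Si](C)(C)C(C)(C)C)cc(OCOC)c(CC=C(C)C)c2OCOC)ccc(OCOC)c1CC=C(C)C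
A4 | alternative 2 | (2R)-1-[6-(tert-butyldimethylsilyloxy)-2,4-bis(methoxymethoxy)-3-(3-methylbut-2-en-1-yl)phenyl]-2,3-dihydroxy-2-[2-methoxy-4-(methoxymethoxy)-3-(3-methylbut-2-en-1-yl)phenyl]propan-1-one | COc1c([C@@](O)(CO)C(=O)c2c(O[Si](C)(C)C(C)(C)C)cc(OCOC)c(CC=C(C)C)c2OCOC)ccc(OCOC)c1CC=C(C)C
A5 | alternative 3 | 6-{2-[2-methoxy-4-(methoxymethoxy)-3-(3-methylbut-2-en-1-yl)phenyl]-2-oxoethoxy}-2,4-bis(methoxymethoxy)-3-(3-methylbut-2-en-1-yl)benzaldehyde | COc1c(C(=O)COc2cc(OCOC)c(CC=C(C)C)c(OCOC)c2C=O)ccc(OCOC)c1CC=C(C)C
A6 | alternative 3 | (3R)-3-hydroxy-3-[2-methoxy-4-(methoxymethoxy)-3-(3-methylbut-2-en-1-yl)phenyl]-5,7-bis(methoxymethoxy)-6-(3-methylbut-2-en-1-yl)-2,3-dihydro-4H-chromen-4-one | COc1c([C@@]2(O)COc3cc(OCOC)c(CC=C(C)C)c(OCOC)c3C2=O)ccc(OCOC)c1CC=C(C)C
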